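**Retrosynthetic overview**
- The target is reached by a late Felkin–Anh hydride reduction of the C1 aroyl ketone, carried out after global O-demethylation because the p-hydroxybenzylic alcohol would not survive acid.
- The indane five-membered ring is the only ring made. It closes through the C3–C3a bond by a cationic Friedel–Crafts alkylation of a p-methoxybenzylic carbinol, which places C3 trans to C2.
- The C3 carbinol and the C1 aryl ketone come from one double aryl-Grignard addition to an aldehyde/Weinreb amide obtained by ozonolysis.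
- The key C1–C2 bond and both of its stereocentres come from an Ireland–Claisen [3,3] rearrangement of an (S,Z)-allyl arylacetate, with 1,3-chirality transfer from the carbinol centre.
- That ester comes from (S)-but-3-yn-2-ol by Sonogashira coupling, Lindlar reduction and esterification; all benzene rings are bought.

Assumption: (S)-but-3-yn-2-ol (≥98% ee, the L-lactic acid configurational series) is taken as an inexpensive commercial chiral building block; it is the only source of chirality.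

**Step 1**
Reactants: 1 (S)-but-3-yn-2-ol; 2 1-iodo-3,5-dimethoxybenzene
Product: 3 (S)-4-(3,5-dimethoxyphenyl)but-3-yn-2-ol
Conditions: PdCl2(PPh3)2 (2 mol%), CuI (4 mol%), Et3N, rt
Reagents that add atoms: none
Why: Sonogashira coupling of the terminal alkyne with the aryl iodide does not touch the propargylic stereocentre.

**Step 2**
Reactants: 3 (S)-4-(3,5-dimethoxyphenyl)but-3-yn-2-ol
Product: 4 (2S,3Z)-4-(3,5-dimethoxyphenyl)but-3-en-2-ol
Conditions: H2 (1 atm), Lindlar catalyst, quinoline, EtOAc, rt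
Reagents that add atoms: none
Why: Lindlar semihydrogenation adds H2 syn and stops at the (Z)-alkene, the geometry the later chair transition state needs, while the carbinol centre is untouched.

**Step 3**
Reactants: 4 (2S,3Z)-4-(3,5-dimethoxyphenyl)but-3-en-2-ol; 5 (3,5-dimethoxyphenyl)acetic acid
Product: 6 (2S,3Z)-4-(3,5-dimethoxyphenyl)but-3-en-2-yl (3,5-dimethoxyphenyl)acetate
Conditions: DCC, DMAP (cat.), CH2Cl2, 0 °C → rt
Reagents that add atoms: none
Why: Steglich esterification acylates the secondary allylic alcohol on oxygen with retention at the carbinol carbon.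

**Step 4**
Reactants: 6 (2S,3Z)-4-(3,5-dimethoxyphenyl)but-3-en-2-yl (3,5-dimethoxyphenyl)acetate
Product: 9 (2R,3S,4E)-2,3-bis(3,5-dimethoxyphenyl)hex-4-enoic acid, via silyl ketene acetal 7 (not isolated), via trimethylsilyl ester 8 (not isolated)
Conditions: LiHMDS, TMSCl, Et3N, THF, −78 °C → rt → 50 °C; then 1 M HCl
Reagents that add atoms: none
Why: Ireland–Claisen [3,3]-sigmatropic rearrangement in which the arylacetate gives the (Z)-silyl ketene acetal (aryl cis to OSi) and a chair transition state with the carbinol methyl equatorial (an axial methyl would clash with the (Z)-aryl group) forms the new C–C bond suprafacially, so the (S)-carbinol chirality is transferred to the (2R,3S) pair and an (E)-propenyl group is left.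

**Step 5**
Reactants: 9 (2R,3S,4E)-2,3-bis(3,5-dimethoxyphenyl)hex-4-enoic acid; 10 N,O-dimethylhydroxylamine hydrochloride
Product: 11 (2R,3S,4E)-2,3-bis(3,5-dimethoxyphenyl)-N-methoxy-N-methylhex-4-enamide
Conditions: EDC·HCl, HOBt, N-methylmorpholine, CH2Cl2, 0 °C → rt
Reagents that add atoms: none
Why: Carbodiimide/HOBt amide coupling gives the Weinreb amide under conditions mild enough to keep the α-aryl stereocentre.

**Step 6**
Reactants: 11 (2R,3S,4E)-2,3-bis(3,5-dimethoxyphenyl)-N-methoxy-N-methylhex-4-enamide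
Product: 13 (2R,3S)-2,3-bis(3,5-dimethoxyphenyl)-N-methoxy-N-methyl-4-oxobutanamide, via ozonide 12 (not isolated)
Conditions: O3, CH2Cl2, −78 °C (Sudan III end-point); then Me2S, −78 °C → rt; used crude
Reagents that add atoms: ozone, [O-][O+]=O
Why: Ozonolysis with reductive work-up cleaves the only C=C bond, which reacts far faster than the dimethoxyarenes when ozone is titrated to an indicator end-point, and no stereocentre is formed.

**Step 7**
Reactants: 13 (2R,3S)-2,3-bis(3,5-dimethoxyphenyl)-N-methoxy-N-methyl-4-oxobutanamide; 14 (4-methoxyphenyl)magnesium bromide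
Product: 17 (2R,3S,4RS)-4-hydroxy-2,3-bis(3,5-dimethoxyphenyl)-1,4-bis(4-methoxyphenyl)butan-1-one, via bromomagnesium alkoxide 15 (not isolated), via tetrahedral adduct 16 (not isolated)
Conditions: 14 (4 equiv), THF, −78 °C → 0 °C; sat. aq. NH4Cl
Reagents that add atoms: none
Why: Grignard addition occurs first at the aldehyde at −78 °C and then at the Weinreb amide on warming, which stops at the ketone stage, and the new C4 carbinol mixture is irrelevant because that centre is ionised in the next step.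

**Step 8**
Reactants: 17 (2R,3S,4RS)-4-hydroxy-2,3-bis(3,5-dimethoxyphenyl)-1,4-bis(4-methoxyphenyl)butan-1-one
Product: 19 [(1R,2S,3R)-2-(3,5-dihydroxyphenyl)-4,6-dihydroxy-3-(4-hydroxyphenyl)-2,3-dihydro-1H-inden-1-yl](4-hydroxyphenyl)methanone, via hexamethyl ether ketone 18 (not isolated)
Conditions: BF3·OEt2 (0.2 equiv), CH2Cl2, −40 → 0 °C; then BBr3 (15 equiv), −78 °C → rt; H2O
Reagents that add atoms: none
Why: Lewis-acid ionisation of the p-methoxybenzylic alcohol and intramolecular Friedel–Crafts alkylation at the ring position ortho/para to the two methoxy groups closes the indane with the C3 aryl trans to the C2 aryl (substrate control), after which BBr3 cleaves all six aryl methyl ethers while the C1 ketone keeps the thermodynamically preferred 1,2-trans arrangement.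

**Step 9**
Reactants: 19 [(1R,2S,3R)-2-(3,5-dihydroxyphenyl)-4,6-dihydroxy-3-(4-hydroxyphenyl)-2,3-dihydro-1H-inden-1-yl](4-hydroxyphenyl)methanone
Product: 20 (1R,2S,3R)-2-(3,5-dihydroxyphenyl)-1-[(R)-hydroxy(4-hydroxyphenyl)methyl]-3-(4-hydroxyphenyl)-2,3-dihydro-1H-indene-4,6-diol
Conditions: NaBH4 (excess), MeOH/THF, 0 °C → rt; aq. NH4Cl to pH 7
Reagents that add atoms: none
Why: Felkin–Anh-controlled hydride reduction with the fused aromatic carbon C7a antiperiplanar to the incoming hydride (the opposite face is blocked by the peri C7–H) is predicted to give the (R)-carbinol by attack past the C1–H.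

**Compound list**
1 | (S)-but-3-yn-2-ol | C[C@H](O)C#C | starting material
2 | 1-iodo-3,5-dimethoxybenzene | COc1cc(I)cc(OC)c1 | starting material
3 | (S)-4-(3,5-dimethoxyphenyl)but-3-yn-2-ol | C[C@H](O)C#Cc1cc(OC)cc(OC)c1 | intermediate
4 | (2S,3Z)-4-(3,5-dimethoxyphenyl)but-3-en-2-ol | C[C@H](O)/C=C\c1cc(OC)cc(OC)c1 | intermediate
5 | (3,5-dimethoxyphenyl)acetic acid | COc1cc(CC(=O)O)cc(OC)c1 | starting material
6 | (2S,3Z)-4-(3,5-dimethoxyphenyl)but-3-en-2-yl (3,5-dimethoxyphenyl)acetate | C[C@H](OC(=O)Cc1cc(OC)cc(OC)c1)/C=C\c1cc(OC)cc(OC)c1 | intermediate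
7 | (Z)-O-trimethylsilyl ketene acetal of 6 (aryl cis to OSiMe3) | C[C@H](O/C(O[Si](C)(C)C)=C/c1cc(OC)cc(OC)c1)/C=C\c1cc(OC)cc(OC)c1 | intermediate
8 | trimethylsilyl (2R,3S,4E)-2,3-bis(3,5-dimethoxyphenyl)hex-4-enoate | C[Si](C)(C)OC(=O)[C@@H](c1cc(OC)cc(OC)c1)[C@@H](c1cc(OC)cc(OC)c1)/C=C/C | intermediate
9 | (2R,3S,4E)-2,3-bis(3,5-dimethoxyphenyl)hex-4-enoic acid | OC(=O)[C@@H](c1cc(OC)cc(OC)c1)[C@@H](c1cc(OC)cc(OC)c1)/C=C/C | intermediate
10 | N,O-dimethylhydroxylamine hydrochloride | CNOC.Cl | starting material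
11 | (2R,3S,4E)-2,3-bis(3,5-dimethoxyphenyl)-N-methoxy-N-methylhex-4-enamide | CON(C)C(=O)[C@@H](c1cc(OC)cc(OC)c1)[C@@H](c1cc(OC)cc(OC)c1)/C=C/C | intermediate
12 | (2R,3S)-2,3-bis(3,5-dimethoxyphenyl)-N-methoxy-N-methyl-3-(5-methyl-1,2,4-trioxolan-3-yl)propanamide (ozonide) | CON(C)C(=O)[C@@H](c1cc(OC)cc(OC)c1)[C@@H](c1cc(OC)cc(OC)c1)C1OOC(C)O1 | intermediate
13 | (2R,3S)-2,3-bis(3,5-dimethoxyphenyl)-N-methoxy-N-methyl-4-oxobutanamide | CON(C)C(=O)[C@@H](c1cc(OC)cc(OC)c1)[C@@H](c1cc(OC)cc(OC)c1)C=O | intermediate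
14 | (4-methoxyphenyl)magnesium bromide | COc1ccc([Mg]Br)cc1 | starting material
15 | bromomagnesium alkoxide of (2R,3S,4RS)-4-hydroxy-2,3-bis(3,5-dimethoxyphenyl)-N-methoxy-4-(4-methoxyphenyl)-N-methylbutanamide | CON(C)C(=O)[C@@H](c1cc(OC)cc(OC)c1)[C@@H](c1cc(OC)cc(OC)c1)C(O[Mg]Br)c1ccc(OC)cc1 | intermediate
16 | tetrahedral bis(bromomagnesium) adduct of 15 with 14 at the amide carbon | COc1ccc(cc1)C(O[Mg]Br)(N(C)OC)[C@@H](c1cc(OC)cc(OC)c1)[C@@H](c1cc(OC)cc(OC)c1)C(O[Mg]Br)c1ccc(OC)cc1 | intermediate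
17 | (2R,3S,4RS)-4-hydroxy-2,3-bis(3,5-dimethoxyphenyl)-1,4-bis(4-methoxyphenyl)butan-1-one | COc1ccc(cc1)C(=O)[C@@H](c1cc(OC)cc(OC)c1)[C@@H](c1cc(OC)cc(OC)c1)C(O)c1ccc(OC)cc1 | intermediate
18 | [(1R,2S,3R)-2-(3,5-dimethoxyphenyl)-4,6-dimethoxy-3-(4-methoxyphenyl)-2,3-dihydro-1H-inden-1-yl](4-methoxyphenyl)methanone | COc1ccc([C@@H]2c3c(OC)cc(OC)cc3[C@H](C(=O)c3ccc(OC)cc3)[C@H]2c2cc(OC)cc(OC)c2)cc1 | intermediate
19 | [(1R,2S,3R)-2-(3,5-dihydroxyphenyl)-4,6-dihydroxy-3-(4-hydroxyphenyl)-2,3-dihydro-1H-inden-1-yl](4-hydroxyphenyl)methanone | Oc1ccc([C@@H]2c3c(O)cc(O)cc3[C@H](C(=O)c3ccc(O)cc3)[C@H]2c2cc(O)cc(O)c2)cc1 | intermediate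
20 | (1R,2S,3R)-2-(3,5-dihydroxyphenyl)-1-[(R)-hydroxy(4-hydroxyphenyl)methyl]-3-(4-hydroxyphenyl)-2,3-dihydro-1H-indene-4,6-diol | Oc1ccc([C@@H]2c3c(O)cc(O)cc3[C@H]([C@@H](O)c3ccc(O)cc3)[C@H]2c2cc(O)cc(O)c2)cc1 | target

**Totals**
Total step count: 9. Longest linear sequence: 9 steps (1 → 20).

**Steps most likely to fail**

Step 7. The α-aryl aldehyde 13 is enolisable, which would erode the C3 centre. The first-formed alkoxide may also lactonise onto the Weinreb amide and open the way to over-addition. The fallback sets out from acid 9 and keeps the two electrophiles apart. Ozonolysis of 9 (O3, CH2Cl2, −78 °C; Me2S) gives (2R,3S)-2,3-bis(3,5-dimethoxyphenyl)-4-oxobutanoic acid F1. Treating it with 14 (3 equiv, THF, −78 → 0 °C) and an acidic work-up gives the γ-lactone (3R,4S,5RS)-3,4-bis(3,5-dimethoxyphenyl)-5-(4-methoxyphenyl)oxolan-2-one F2. One equivalent of 14 at −78 °C then opens the lactone to the γ-hydroxy ketone, and the route is rejoined at 17.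

Step 8. The γ-hydroxy ketone can divert through its cyclic hemiketal or through E1 elimination before the ring closes, and the one-pot demethylation leaves no chance to purify. The fallback sets out from 13 and closes the ring before the ketone exists. Adding 14 (1.1 equiv, −78 °C) to the aldehyde alone gives (2R,3S,4RS)-4-hydroxy-2,3-bis(3,5-dimethoxyphenyl)-N-methoxy-4-(4-methoxyphenyl)-N-methylbutanamide F3. BF3·OEt2 in CH2Cl2 cyclises it to (1R,2S,3R)-2-(3,5-dimethoxyphenyl)-N,4,6-trimethoxy-3-(4-methoxyphenyl)-N-methyl-2,3-dihydro-1H-indene-1-carboxamide F4, which is isolated and checked. A second portion of 14 at 0 °C gives the ketone, so the route is rejoined at 18, now isolated and demethylated with BBr3 in a separate operation to 19.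

Step 9. The phenoxides formed from the hexaphenol slow the reduction, and the selectivity with NaBH4 may be modest. The fallback sets out from 19. TBSCl/imidazole in DMF gives the hexakis(tert-butyldimethylsilyl) ether of ketone 19, F5. L-Selectride in THF at −78 °C, a bulky hydride that sharpens the Felkin–Anh preference, gives the hexakis(tert-butyldimethylsilyl) ether of the (R)-carbinol, F6. TBAF buffered with AcOH in THF at 0 °C removes the silyl groups, and the route is rejoined at 20.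

**Further compounds**
F1 | step 7 | (2R,3S)-2,3-bis(3,5-dimethoxyphenyl)-4-oxobutanoic acid | OC(=O)[C@@H](c1cc(OC)cc(OC)c1)[C@@H](c1cc(OC)cc(OC)c1)C=O
F2 | step 7 | (3R,4S,5RS)-3,4-bis(3,5-dimethoxyphenyl)-5-(4-methoxyphenyl)oxolan-2-one | O=C1[C@@H](c2cc(OC)cc(OC)c2)[C@@H](c2cc(OC)cc(OC)c2)C(c2ccc(OC)cc2)O1
F3 | step 8 | (2R,3S,4RS)-4-hydroxy-2,3-bis(3,5-dimethoxyphenyl)-N-methoxy-4-(4-methoxyphenyl)-N-methylbutanamide | CON(C)C(=O)[C@@H](c1cc(OC)cc(OC)c1)[C@@H](c1cc(OC)cc(OC)c1)C(O)c1ccc(OC)cc1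
F4 | step 8 | (1R,2S,3R)-2-(3,5-dimethoxyphenyl)-N,4,6-trimethoxy-3-(4-methoxyphenyl)-N-methyl-2,3-dihydro-1H-indene-1-carboxamide | COc1ccc([C@@H]2c3c(OC)cc(OC)cc3[C@H](C(=O)N(C)OC)[C@H]2c2cc(OC)cc(OC)c2)cc1
F5 | step 9 | hexakis(tert-butyldimethylsilyl) ether of ketone 19 | CC(C)(C)[Si](C)(C)Oc1ccc([C@@H]2c3c(O[Si](C)(C)C(C)(C)C)cc(O[Si](C)(C)C(C)(C)C)cc3[C@H](C(=O)c3ccc(O[Si](C)(C)C(C)(C)C)cc3)[C@H]2c2cc(O[Si](C)(C)C(C)(C)C)cc(O[Si](C)(C)C(C)(C)C)c2)cc1
F6 | step 9 | hexakis(tert-butyldimethylsilyl) aryl ether of 20 (free carbinol) | CC(C)(C)[Si](C)(C)Oc1ccc([C@@H]2c3c(O[Si](C)(C)C(C)(C)C)cc(O[Si](C)(C)C(C)(C)C)cc3[C@H]([C@@H](O)c3ccc(O[Si](C)(C)C(C)(C)C)cc3)[C@H]2c2cc(O[Si](C)(C)C(C)(C)C)cc(O[Si](C)(C)C(C)(C)C)c2)cc1
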